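**Retrosynthetic overview**

- The plan rests on C10, the tertiary carbinol shared by rings A and B and bonded to C1, C5 and C9, next to quaternary C5. It is taken back to a lactone carbonyl on C5 whose ring oxygen is the C3 oxygen.
- Key disconnections are C9–C10 and C1–C10: SmI2 turns an allylic bromide (C9) and a primary iodide (C1) into nucleophiles that add in turn to that carbonyl, closing ring B first and ring A second.
- The precursor is a trans-β-methyl-γ-alkyl butyrolactone made by anti-crotylboration, hydroboration and oxidative lactonisation; C5 is made quaternary by methylation and then alkylation with an allylsilane iodide, and the two halides go in last.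
- End game: C8 methylene to ketone, C6–C7 dehydrogenation, 9α-hydroxylation (Rubottom), C7 acetyl by iodination and Stille coupling, angelate last.

Key step: step 11

Remark on the chemistry: carbons carry the decalin numbering (ring A = C10, C1–C5; ring B = C5–C10) from the first step on and β is the face of the C5 methyl; the anti (3S,4R) alcohol needed for the trans lactone requires the (E)-crotyl reagent, and 12 may be a C5 epimer mixture because that centre is enolised again in step 7.

**Route**

Step 1
Reactants: 1 3-(tert-butyldimethylsilyloxy)propanal; 2 (E)-but-2-ene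
Product: 6 (3S,4R)-1-(tert-butyldimethylsilyloxy)-4-methylhex-5-en-3-ol (anti), via crotylpotassium 3 (not isolated), via crotyldiisopinocampheylborane 4 (not isolated), via borinate ester 5 (not isolated)
Conditions: 2, KOt-Bu, n-BuLi, THF, −78 → −45 °C; (+)-Ipc2BOMe [from (−)-α-pinene], −78 °C; BF3·OEt2; 1, −78 °C; NaOH, H2O2, 0 °C → rt
Reagents that add atoms: none
Why: Brown crotylboration through a closed chair (Zimmerman–Traxler) transition state, in which the (E)-crotyl geometry sets the anti relationship and the isopinocampheyl groups from (−)-α-pinene direct addition to the aldehyde face that gives the 3S carbinol.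

Step 2
Reactants: 6
Product: 8 (3R,4S)-6-(tert-butyldimethylsilyloxy)-3-methylhexane-1,4-diol, via alkylborane 7 (not isolated)
Conditions: 9-BBN (2.5 equiv), THF, 0 °C → rt; NaOH, H2O2, 0 °C
Reagents that add atoms: hydrogen peroxide, OO
Why: Anti-Markovnikov hydroboration of the terminal alkene with bulky 9-BBN and oxidation of the C–B bond with retention should give the primary alcohol without touching either stereocentre or the silyl ether.

Step 3
Reactants: 8
Product: 10 (4R,5S)-5-[2-(tert-butyldimethylsilyloxy)ethyl]-4-methyldihydrofuran-2(3H)-one (trans), via lactol 9 (not isolated)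
Conditions: TEMPO (cat.), PhI(OAc)2, CH2Cl2, rt
Reagents that add atoms: none
Why: Oxidative lactonisation of a 1,4-diol, in which TEMPO/PhI(OAc)2 oxidises the primary alcohol selectively, the aldehyde closes to lactol 9 and is oxidised on to the γ-lactone, whose trans substituents follow from the anti alcohol.

Step 4
Reactants: 10
Product: 12 (3R,4R,5S)-5-[2-(tert-butyldimethylsilyloxy)ethyl]-3,4-dimethyldihydrofuran-2(3H)-one (major epimer), via lithium enolate 11 (not isolated)
Conditions: LiN(i-Pr)2, THF, −78 °C; MeI, −78 → −40 °C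
Reagents that add atoms: iodomethane, CI
Why: Enolate alkylation of the lithium lactone enolate with MeI, which enters mainly trans to the adjacent C4 methyl group.

Step 5
Reactants: 13 3-methylbut-3-en-1-ol
Product: 16 3-[(trimethylsilyl)methyl]but-3-en-1-ol, via dilithio dianion 14 (not isolated), via bis-silyl compound 15 (not isolated)
Conditions: n-BuLi (2.2 equiv), TMEDA, Et2O/hexane, 0 °C → rt; Me3SiCl, −78 °C → rt; 1 M H2SO4, THF, rt
Reagents that add atoms: chlorotrimethylsilane, C[Si](C)(C)Cl
Why: Allylic metalation of the lithium alkoxide with n-BuLi/TMEDA gives the O,C-dianion, both sites are silylated, and dilute acid then cleaves only the Si–O bond.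

Step 6
Reactants: 16
Product: 17 4-iodo-2-[(trimethylsilyl)methyl]but-1-ene
Conditions: PPh3, imidazole, I2, CH2Cl2, 0 °C
Reagents that add atoms: iodine, II
Why: Appel-type iodination, in which iodide displaces the alkoxyphosphonium group by SN2 and the allylsilane is spared because the iodine is bound as the phosphine adduct.

Step 7
Reactants: 12; 17
Product: 19 (3R,4R,5S)-5-[2-(tert-butyldimethylsilyloxy)ethyl]-3,4-dimethyl-3-{3-[(trimethylsilyl)methyl]but-3-en-1-yl}dihydrofuran-2(3H)-one, via lithium enolate 18 (not isolated)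
Conditions: LiN(i-Pr)2, THF, −78 °C; HMPA, 17, −78 → −20 °C
Reagents that add atoms: none
Why: Enolate alkylation of tetrasubstituted enolate 18 by the primary iodide on the face opposite the adjacent C4 methyl, which sets quaternary C5 with its methyl cis to the C4 methyl and the new chain trans to it.

Step 8
Reactants: 19
Product: 20 (3R,4R,5S)-5-(2-hydroxyethyl)-3,4-dimethyl-3-{3-[(trimethylsilyl)methyl]but-3-en-1-yl}dihydrofuran-2(3H)-one
Conditions: PPTS (cat.), MeOH, rt
Reagents that add atoms: none
Why: Acid-catalysed methanolysis of the primary silyl ether under conditions too mild to protodesilylate the allylsilane or open the γ-lactone.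

Step 9
Reactants: 20
Product: 21 (3R,4R,5S)-5-(2-iodoethyl)-3,4-dimethyl-3-{3-[(trimethylsilyl)methyl]but-3-en-1-yl}dihydrofuran-2(3H)-one
Conditions: PPh3, imidazole, I2, CH2Cl2, 0 °C
Reagents that add atoms: iodine, II
Why: Appel-type iodination of the primary C1 alcohol by SN2 displacement of the alkoxyphosphonium ion, with no stereocentre involved.

Step 10
Reactants: 21
Product: 22 (3R,4R,5S)-3-[3-(bromomethyl)but-3-en-1-yl]-5-(2-iodoethyl)-3,4-dimethyldihydrofuran-2(3H)-one
Conditions: NBS, propylene oxide, CH2Cl2, −78 °C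
Reagents that add atoms: N-bromosuccinimide, O=C1CCC(=O)N1Br
Why: Electrophilic bromodesilylation of the allylsilane (SE2′), in which the allylic transposition is without consequence because both termini of the 2-substituted allyl unit are CH2 groups, and the primary iodide and lactone are inert at −78 °C.

Step 11
Reactants: 22
Product: 26 4β,5β-dimethyl-8-methylene-cis-decalin-3β,10β-diol, via allylsamarium diiodide 23 (not isolated), via samarium keto alkoxide 24 (not isolated), via alkylsamarium diiodide 25 (not isolated)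
Conditions: SmI2 (5 equiv), THF, 0 °C, slow addition of 22; then HMPA, 0 °C → rt; aq. NH4Cl
Reagents that add atoms: none
Why: SmI2 reduces the allylic C9–Br bond first (two single-electron transfers) to allylsamarium 23, whose terminus adds to the C10 lactone carbonyl; collapse of the hemiketalate cleaves C10–O and frees the C10 ketone as its C3 samarium alkoxide 24, after which HMPA makes SmI2 strong enough to convert C1–I into alkylsamarium 25, which adds to that ketone. The closest known reaction type is the SmI2-promoted sequential intramolecular nucleophilic acyl substitution and Barbier cyclization of dihalo esters and lactones. Ring B closes by 6-exo-trig attack of C9 on the lactone C=O and ring A by 6-exo-trig attack of C1 on the C10 ketone. C10 is the only new stereocentre: C1 is delivered from the α-face, on which its tether leaves C5, and the trivalent samarium on the β-oriented C3 alkoxide can bridge to the carbonyl oxygen only if that oxygen ends up β, so the cis-fused 10β-ol (OH syn to the C5 methyl) is expected, as in ketol cyclizations onto α-quaternary cyclohexanones. The step needs ordered, chemoselective halide reduction, which the much easier reduction of the allylic bromide than of the primary iodide in HMPA-free THF secures; the two allyl termini are equivalent, so no regiochemical question arises, and C3, C4 and C5 are untouched.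

Step 12
Reactants: 26
Product: 27 3β-acetoxy-4β,5β-dimethyl-8-methylene-cis-decalin-10β-ol
Conditions: Ac2O, pyridine, DMAP (cat.), CH2Cl2, 0 °C → rt
Reagents that add atoms: acetic anhydride, CC(=O)OC(C)=O
Why: Acylation takes only the secondary C3 hydroxyl, because the tertiary ring-fusion C10 hydroxyl is too hindered to react under these conditions.

Step 13
Reactants: 27
Product: 29 3β-acetoxy-10β-hydroxy-4β,5β-dimethyl-cis-decalin-8-one, via ozonide 28 (not isolated)
Conditions: O3, CH2Cl2, −78 °C; PPh3, −78 °C → rt
Reagents that add atoms: ozone, [O-][O+]=O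
Why: Ozonolysis of the only alkene and reduction of the ozonide with PPh3 should unveil the C8 ketone, since no other group reacts with ozone.

Step 14
Reactants: 29
Product: 30 3β-acetoxy-10β-hydroxy-4β,5β-dimethyl-cis-decal-6-en-8-one
Conditions: IBX, 4-methoxypyridine N-oxide, DMSO, rt
Reagents that add atoms: none
Why: IBX dehydrogenation (capture of the enol by the hypervalent iodine reagent, then elimination) can only form the C6–C7 double bond because C10 on the other side of the ketone has no hydrogen, and room temperature should spare the β-hydroxy ketone from dehydration.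

Step 15
Reactants: 30
Product: 33 3β-acetoxy-9α,10β-dihydroxy-4β,5β-dimethyl-cis-decal-6-en-8-one, via bis-silyl dienol ether 31 (not isolated), via bis-silyl ketol 32 (not isolated)
Conditions: Me3SiOTf, Et3N, CH2Cl2, 0 °C; mCPBA, NaHCO3, CH2Cl2, −20 °C; 1 M HCl, THF, 0 °C
Reagents that add atoms: 3-chloroperoxybenzoic acid, OOC(=O)c1cccc(Cl)c1
Why: Rubottom oxidation, in which soft enolisation can only go toward C9 (C7 is sp2 and C5 has no hydrogen) and also silylates the C10 hydroxyl, and the peracid should epoxidise the electron-rich C8–C9 enol ether from the α-face opposite the bulky 10β-silyloxy group to give the 9α-hydroxy ketone after silyl migration and acidic work-up.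

Step 16
Reactants: 33
Product: 34 3β-acetoxy-9α,10β-dihydroxy-7-iodo-4β,5β-dimethyl-cis-decal-6-en-8-one
Conditions: I2, pyridine, CH2Cl2, rt
Reagents that add atoms: iodine, II
Why: α-Iodination of the enone by addition–elimination (pyridine adds at C6, the enolate is iodinated, pyridine is expelled) places iodine on C7, the only α-vinylic position.

Step 17
Reactants: 34
Product: 36 3β-acetoxy-7-acetyl-9α,10β-dihydroxy-4β,5β-dimethyl-cis-decal-6-en-8-one, via ethoxyvinyl dienone 35 (not isolated)
Conditions: tributyl(1-ethoxyvinyl)stannane, Pd(PPh3)4 (cat.), CuI (cat.), DMF, 45 °C; 1 M HCl, THF, 0 °C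
Reagents that add atoms: tributyl(1-ethoxyvinyl)stannane, CCCC[Sn](CCCC)(CCCC)C(=C)OCC; water, O
Why: Stille coupling (zerovalent palladium inserts into the C7–I bond, the 1-ethoxyvinyl group is transferred from tin, reductive elimination) followed by mild acid hydrolysis of the enol ether should give the C7 acetyl group.

Step 18
Reactants: 36; 37 angelic acid
Product: 39 3β-acetoxy-7-acetyl-9α-angeloyloxy-10β-hydroxy-4β,5β-dimethyl-cis-decal-6-en-8-one (CNP0196241.1), via mixed anhydride 38 (not isolated)
Conditions: 37, 2,4,6-Cl3C6H2COCl, Et3N, toluene, rt; then 36, toluene, 80 °C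
Reagents that add atoms: none
Why: Yamaguchi-type esterification through the mixed 2,4,6-trichlorobenzoic anhydride, run thermally without a nucleophilic catalyst, should acylate the secondary C9 hydroxyl with retention of the Z geometry while the tertiary C10 hydroxyl stays free.

**Compound list**

1 | 3-(tert-butyldimethylsilyloxy)propanal | CC(C)(C)[Si](C)(C)OCCC=O | starting material
2 | (E)-but-2-ene | C/C=C/C | starting material
3 | (E)-crotylpotassium | C/C=C/[CH2-].[K+] | intermediate (not isolated)
4 | (E)-crotyldiisopinocampheylborane, Ipc groups from (−)-α-pinene | C/C=C/CB([C@H]1C[C@H]2C[C@@H]([C@@H]1C)C2(C)C)[C@H]1C[C@H]2C[C@@H]([C@@H]1C)C2(C)C | intermediate (not isolated)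
5 | diisopinocampheylborinate ester of 6 | C=C[C@@H](C)[C@H](CCO[Si](C)(C)C(C)(C)C)OB([C@H]1C[C@H]2C[C@@H]([C@@H]1C)C2(C)C)[C@H]1C[C@H]2C[C@@H]([C@@H]1C)C2(C)C | intermediate (not isolated)
6 | (3S,4R)-1-(tert-butyldimethylsilyloxy)-4-methylhex-5-en-3-ol | C=C[C@@H](C)[C@@H](O)CCO[Si](C)(C)C(C)(C)C | intermediate
7 | B-alkyl-9-borabicyclo[3.3.1]nonane from 6 (boron on the terminal carbon) | B1(C2CCCC1CCC2)CC[C@@H](C)[C@@H](O)CCO[Si](C)(C)C(C)(C)C | intermediate (not isolated)
8 | (3R,4S)-6-(tert-butyldimethylsilyloxy)-3-methylhexane-1,4-diol | OCC[C@@H](C)[C@@H](O)CCO[Si](C)(C)C(C)(C)C | intermediate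
9 | (4R,5S)-5-[2-(tert-butyldimethylsilyloxy)ethyl]-4-methyltetrahydrofuran-2-ol (anomer mixture) | OC1C[C@@H](C)[C@H](CCO[Si](C)(C)C(C)(C)C)O1 | intermediate (not isolated)
10 | (4R,5S)-5-[2-(tert-butyldimethylsilyloxy)ethyl]-4-methyldihydrofuran-2(3H)-one | O=C1O[C@@H](CCO[Si](C)(C)C(C)(C)C)[C@H](C)C1 | intermediate
11 | lithium enolate of 10 | [Li+].[O-]C1=C[C@@H](C)[C@H](CCO[Si](C)(C)C(C)(C)C)O1 | intermediate (not isolated)
12 | (3R,4R,5S)-5-[2-(tert-butyldimethylsilyloxy)ethyl]-3,4-dimethyldihydrofuran-2(3H)-one | O=C1O[C@@H](CCO[Si](C)(C)C(C)(C)C)[C@H](C)[C@H]1C | intermediate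
13 | 3-methylbut-3-en-1-ol | C=C(C)CCO | starting material
14 | dilithio O,C-dianion of 13 | [Li+].[Li+].[CH2-]C(=C)CC[O-] | intermediate (not isolated)
15 | trimethyl{2-[2-(trimethylsilyloxy)ethyl]allyl}silane | C=C(CCO[Si](C)(C)C)C[Si](C)(C)C | intermediate (not isolated)
16 | 3-[(trimethylsilyl)methyl]but-3-en-1-ol | C=C(CCO)C[Si](C)(C)C | intermediate
17 | 4-iodo-2-[(trimethylsilyl)methyl]but-1-ene | C=C(CCI)C[Si](C)(C)C | intermediate
18 | lithium enolate of 12 | [Li+].[O-]C1=C(C)[C@@H](C)[C@H](CCO[Si](C)(C)C(C)(C)C)O1 | intermediate (not isolated)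
19 | (3R,4R,5S)-5-[2-(tert-butyldimethylsilyloxy)ethyl]-3,4-dimethyl-3-{3-[(trimethylsilyl)methyl]but-3-en-1-yl}dihydrofuran-2(3H)-one | O=C1O[C@@H](CCO[Si](C)(C)C(C)(C)C)[C@H](C)[C@@]1(C)CCC(=C)C[Si](C)(C)C | intermediate
20 | (3R,4R,5S)-5-(2-hydroxyethyl)-3,4-dimethyl-3-{3-[(trimethylsilyl)methyl]but-3-en-1-yl}dihydrofuran-2(3H)-one | O=C1O[C@@H](CCO)[C@H](C)[C@@]1(C)CCC(=C)C[Si](C)(C)C | intermediate
21 | (3R,4R,5S)-5-(2-iodoethyl)-3,4-dimethyl-3-{3-[(trimethylsilyl)methyl]but-3-en-1-yl}dihydrofuran-2(3H)-one | O=C1O[C@@H](CCI)[C@H](C)[C@@]1(C)CCC(=C)C[Si](C)(C)C | intermediate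
22 | (3R,4R,5S)-3-[3-(bromomethyl)but-3-en-1-yl]-5-(2-iodoethyl)-3,4-dimethyldihydrofuran-2(3H)-one (key-step precursor) | O=C1O[C@@H](CCI)[C@H](C)[C@@]1(C)CCC(=C)CBr | intermediate
23 | allylsamarium diiodide from 22 (Sm on C9) | O=C1O[C@@H](CCI)[C@H](C)[C@@]1(C)CCC(=C)C[Sm](I)I | intermediate (not isolated)
24 | ring B ketone: 2-methyl-5-methylenecyclohexanone bearing on C5 the CH(CH3)–CH(OSmI2)–CH2CH2I chain | O=C1CC(=C)CC[C@]1(C)[C@@H](C)[C@@H](O[Sm](I)I)CCI | intermediate (not isolated)
25 | alkylsamarium diiodide from 24 (Sm on C1) | O=C1CC(=C)CC[C@]1(C)[C@@H](C)[C@@H](O[Sm](I)I)CC[Sm](I)I | intermediate (not isolated)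
26 | 4β,5β-dimethyl-8-methylene-cis-decalin-3β,10β-diol (key-step product) | C1C(=C)CC[C@]2(C)[C@@H](C)[C@@H](O)CC[C@]12O | intermediate
27 | 3β-acetoxy-4β,5β-dimethyl-8-methylene-cis-decalin-10β-ol | C1C(=C)CC[C@]2(C)[C@@H](C)[C@@H](OC(C)=O)CC[C@]12O | intermediate
28 | spiro 1,2,4-trioxolane (secondary ozonide) at C8 of 27 | C1C3(OOCO3)CC[C@]2(C)[C@@H](C)[C@@H](OC(C)=O)CC[C@]12O | intermediate (not isolated)
29 | 3β-acetoxy-10β-hydroxy-4β,5β-dimethyl-cis-decalin-8-one | C1C(=O)CC[C@]2(C)[C@@H](C)[C@@H](OC(C)=O)CC[C@]12O | intermediate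
30 | 3β-acetoxy-10β-hydroxy-4β,5β-dimethyl-cis-decal-6-en-8-one | C1C(=O)C=C[C@]2(C)[C@@H](C)[C@@H](OC(C)=O)CC[C@]12O | intermediate
31 | 3β-acetoxy-8,10β-bis(trimethylsilyloxy)-4β,5β-dimethyl-cis-decala-6,8-diene | C1=C(O[Si](C)(C)C)C=C[C@]2(C)[C@@H](C)[C@@H](OC(C)=O)CC[C@]12O[Si](C)(C)C | intermediate (not isolated)
32 | 3β-acetoxy-9α,10β-bis(trimethylsilyloxy)-4β,5β-dimethyl-cis-decal-6-en-8-one | C[Si](C)(C)O[C@@H]1C(=O)C=C[C@]2(C)[C@@H](C)[C@@H](OC(C)=O)CC[C@]12O[Si](C)(C)C | intermediate (not isolated)
33 | 3β-acetoxy-9α,10β-dihydroxy-4β,5β-dimethyl-cis-decal-6-en-8-one | O[C@@H]1C(=O)C=C[C@]2(C)[C@@H](C)[C@@H](OC(C)=O)CC[C@]12O | intermediate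
34 | 3β-acetoxy-9α,10β-dihydroxy-7-iodo-4β,5β-dimethyl-cis-decal-6-en-8-one | O[C@@H]1C(=O)C(I)=C[C@]2(C)[C@@H](C)[C@@H](OC(C)=O)CC[C@]12O | intermediate
35 | 3β-acetoxy-7-(1-ethoxyvinyl)-9α,10β-dihydroxy-4β,5β-dimethyl-cis-decal-6-en-8-one | O[C@@H]1C(=O)C(C(=C)OCC)=C[C@]2(C)[C@@H](C)[C@@H](OC(C)=O)CC[C@]12O | intermediate (not isolated)
36 | 3β-acetoxy-7-acetyl-9α,10β-dihydroxy-4β,5β-dimethyl-cis-decal-6-en-8-one | O[C@@H]1C(=O)C(C(C)=O)=C[C@]2(C)[C@@H](C)[C@@H](OC(C)=O)CC[C@]12O | intermediate
37 | angelic acid, (Z)-2-methylbut-2-enoic acid | C/C=C(/C)C(O)=O | starting material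
38 | angelic 2,4,6-trichlorobenzoic anhydride | C/C=C(/C)C(=O)OC(=O)c1c(Cl)cc(Cl)cc1Cl | intermediate (not isolated)
39 | 3β-acetoxy-7-acetyl-9α-angeloyloxy-10β-hydroxy-4β,5β-dimethyl-cis-decal-6-en-8-one (CNP0196241.1) | C/C=C(/C)C(=O)O[C@@H]1C(=O)C(C(C)=O)=C[C@]2(C)[C@@H](C)[C@@H](OC(C)=O)CC[C@]12O | target

**Step count and risks**

Total steps: 18. Longest linear sequence: 16 steps (steps 1–4 and 7–18, from 1 to 39); steps 5 and 6 make the side-chain iodide 17.

The three steps most likely to fail:

1. Step 11 (key step). Three processes may interfere. A proton may pass from the doubly activated C9 methylene of ketone 24 to the samarium alkoxide or to the C1 organosamarium, so that C1 is quenched before ring A closes. C1 may add to the β-face of C10 and give the trans fusion. Allyl radicals may couple between molecules. The fallback sets out from iodide 21, in which the allylsilane is still in place. Iodine–lithium exchange with t-BuLi (Et2O/pentane, −78 °C) lets the C1 carbanion add to the lactone carbonyl first, and collapse of the bridged hemiketal alkoxide should give, after work-up, (2R,3R,4S)-4-hydroxy-2,3-dimethyl-2-{3-[(trimethylsilyl)methyl]but-3-en-1-yl}cyclohexan-1-one F1, in which ring A is closed and the C10 ketone has no doubly activated α-hydrogen. TiCl4 (CH2Cl2, −78 °C) should then close ring B by intramolecular Hosomi–Sakurai addition of the allylsilane to the C10 ketone, with the titanium chelate between the C3 oxygen and the ketone oxygen favouring the cis fusion. The route is rejoined at diol 26.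

2. Step 15. The peracid may add to the β-face of the dienol ether and give the 9β-hydroxy epimer, because both faces of ring B carry a substituent at C10 and C5. The fallback sets out from enone 30 and applies if electrophiles prove to add to the β-face. The same dienol ether 31 is brominated with NBS (THF, −78 °C) and worked up with dilute acid to give 3β-acetoxy-9β-bromo-10β-hydroxy-4β,5β-dimethyl-cis-decal-6-en-8-one F2. SN2 displacement with HCO2Cs in DMF should invert C9 and give 3β-acetoxy-9α-formyloxy-10β-hydroxy-4β,5β-dimethyl-cis-decal-6-en-8-one F3. KHCO3 in MeOH at 0 °C should remove the formate while the C3 acetate survives, and the route is rejoined at 33.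

3. Step 18. The activated angeloyl group may isomerise from Z to E (tiglate), or the hindered C9 hydroxyl, flanked by the C8 ketone and quaternary C10, may not acylate. The fallback sets out from 36 and builds the Z alkene on the ester instead of transferring it. DCC/DMAP esterification with 2-[bis(2,2,2-trifluoroethoxy)phosphoryl]propanoic acid (no alkene to isomerise, so a nucleophilic catalyst can be used) should give the 9α-{2-[bis(2,2,2-trifluoroethoxy)phosphoryl]propanoyloxy} ester of 36 F4. Still–Gennari olefination with acetaldehyde (K2CO3, 18-crown-6, toluene, −20 °C) should then form the Z-configured 2-methylbut-2-enoate and arrive at target 39.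

Further compounds
F1 | step 11 | (2R,3R,4S)-4-hydroxy-2,3-dimethyl-2-{3-[(trimethylsilyl)methyl]but-3-en-1-yl}cyclohexan-1-one | O=C1CC[C@H](O)[C@H](C)[C@@]1(C)CCC(=C)C[Si](C)(C)C
F2 | step 15 | 3β-acetoxy-9β-bromo-10β-hydroxy-4β,5β-dimethyl-cis-decal-6-en-8-one | Br[C@H]1C(=O)C=C[C@]2(C)[C@@H](C)[C@@H](OC(C)=O)CC[C@]12O
F3 | step 15 | 3β-acetoxy-9α-formyloxy-10β-hydroxy-4β,5β-dimethyl-cis-decal-6-en-8-one | O=CO[C@@H]1C(=O)C=C[C@]2(C)[C@@H](C)[C@@H](OC(C)=O)CC[C@]12O
F4 | step 18 | 9α-{2-[bis(2,2,2-trifluoroethoxy)phosphoryl]propanoyloxy} ester of 36 | CC(P(=O)(OCC(F)(F)F)OCC(F)(F)F)C(=O)O[C@@H]1C(=O)C(C(C)=O)=C[C@]2(C)[C@@H](C)[C@@H](OC(C)=O)CC[C@]12O
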